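The route rests on opening ring C between O1 and C2, which leads back to an acyclic (E)-chalcone. The key step exploits that C2 is the β-carbon of the C4 ketone and benzylic to ring B. O1 sits on C8a of ring A, ortho to the acyl-bearing C4a. One catalytic asymmetric 6-endo-trig oxa-Michael addition closes ring C, sets (2S) and fixes the 6-geranyl rather than the 8-geranyl pattern. Its precursor has a single free phenol, next to the unsubstituted ring A carbon. The other three phenolic oxygens are methoxymethyl ethers. This pattern comes from a symmetric 4-geranyl-3,5-dioxygenated phenol made by directed metalation and C–H borylation.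

Key step: step 8

Abbreviations: geranyl = (2E)-3,7-dimethylocta-2,6-dien-1-yl; MOM = methoxymethyl; EE = 1-ethoxyethyl; ring A = benzo ring, ring B = 2-aryl ring, ring C = pyranone ring.

Assumption: the quinidine-derived thiourea is taken to open the Si face of the β-carbon and so give (2S), by analogy with this catalyst family in conjugate additions to chalcones; the quinine-derived pseudoenantiomer is its mirror-image tool.

Remark: EE-bearing compounds are epimer mixtures at the acetal carbon, which is lost in step 7.

Step 1
Reactants: 1 resorcinol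
Product: 2 1,3-bis(methoxymethoxy)benzene
Conditions: MOMCl, i-Pr2NEt (DIPEA), CH2Cl2, 0 °C to rt
Reagents that add atoms: chloromethyl methyl ether COCCl
Why: O-alkylation of both phenols with the reactive α-chloro ether gives the bis-acetal, which protects the future O5 and O7 and directs the next metalation.

Step 2
Reactants: 2 1,3-bis(methoxymethoxy)benzene; 3 geranyl bromide
Product: 5 2-geranyl-1,3-bis(methoxymethoxy)benzene, via aryllithium 4 (not isolated)
Conditions: n-BuLi, THF, 0 °C to rt; then 3, −78 °C to rt
Reagents that add atoms: n-butyllithium [Li]CCCC (supplies only the lithium of intermediate 4)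
Why: Directed ortho-metalation occurs at the carbon between the two coordinating OMOM groups, and SN2 alkylation with the primary allylic bromide keeps the E geometry of the chain.

Step 3
Reactants: 5 2-geranyl-1,3-bis(methoxymethoxy)benzene
Product: 7 4-geranyl-3,5-bis(methoxymethoxy)phenol, via arylboronate 6 (not isolated)
Conditions: [Ir(OMe)(cod)]2 (cat.), 4,4'-di-tert-butyl-2,2'-bipyridine (cat.), B2pin2 (0.6 equiv), THF, 65 °C; then 30% aq H2O2, aq NaOH, 0 °C
Reagents that add atoms: hydrogen peroxide OO; bis(pinacolato)diboron CC1(C)OB(OC1(C)C)B1OC(C)(C)C(C)(C)O1 (supplies only the boronate group of intermediate 6)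
Why: Sterically governed iridium-catalysed C–H borylation reaches only the ring C–H that has no ortho substituent, and oxidation of the C–B bond gives the symmetric phenol whose oxygen becomes O1, while trisubstituted alkenes should be inert to both operations.

Step 4
Reactants: 7 4-geranyl-3,5-bis(methoxymethoxy)phenol
Product: 8 1-(1-ethoxyethoxy)-4-geranyl-3,5-bis(methoxymethoxy)benzene
Conditions: ethyl vinyl ether, pyridinium p-toluenesulfonate (PPTS, cat.), CH2Cl2, rt
Reagents that add atoms: ethyl vinyl ether C=COCC
Why: Acid-catalysed addition of the phenol to the vinyl ether gives a mixed acetal that directs lithiation like MOM but is far more acid-labile, so it can later be removed alone.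

Step 5
Reactants: 9 syringaldehyde
Product: 10 3,5-dimethoxy-4-(methoxymethoxy)benzaldehyde
Conditions: MOMCl, DIPEA, CH2Cl2, 0 °C to rt
Reagents that add atoms: chloromethyl methyl ether COCCl
Why: O-alkylation caps the acidic ring B phenol so that it neither quenches the aryllithium of step 7 nor deactivates the enone of step 8.

Step 6
Reactants: 10 3,5-dimethoxy-4-(methoxymethoxy)benzaldehyde; 11 diethyl [2-(methoxy(methyl)amino)-2-oxoethyl]phosphonate
Product: 12 (E)-3-[3,5-dimethoxy-4-(methoxymethoxy)phenyl]-N-methoxy-N-methylprop-2-enamide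
Conditions: LiCl, DBU, MeCN, rt
Reagents that add atoms: none
Why: Horner–Wadsworth–Emmons olefination of an aromatic aldehyde with a stabilised phosphonate under mild LiCl/amine conditions should give the E-enamide.

Step 7
Reactants: 8 1-(1-ethoxyethoxy)-4-geranyl-3,5-bis(methoxymethoxy)benzene; 12 (E)-3-[3,5-dimethoxy-4-(methoxymethoxy)phenyl]-N-methoxy-N-methylprop-2-enamide
Product: 15 (E)-1-[3-geranyl-6-hydroxy-2,4-bis(methoxymethoxy)phenyl]-3-[3,5-dimethoxy-4-(methoxymethoxy)phenyl]prop-2-en-1-one, via aryllithium 13 (not isolated), via EE-protected chalcone 14 (not isolated)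
Conditions: n-BuLi, THF, 0 °C; then 12, −78 to 0 °C; AcOH quench; crude product in MeOH, PPTS (cat.), rt
Reagents that add atoms: n-butyllithium [Li]CCCC (supplies only the lithium of intermediate 13)
Why: The two remaining ring C–H bonds are equivalent and each lies between two acetal oxygens, so directed ortho-metalation gives one aryllithium, whose 1,2-addition to the Weinreb amide stops at the chelated adduct and gives the enone on quench, after which mild methanolysis removes only the EE acetal.

Step 8
Reactants: 15 (E)-1-[3-geranyl-6-hydroxy-2,4-bis(methoxymethoxy)phenyl]-3-[3,5-dimethoxy-4-(methoxymethoxy)phenyl]prop-2-en-1-one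
Product: 16 (2S)-2-[3,5-dimethoxy-4-(methoxymethoxy)phenyl]-6-geranyl-5,7-bis(methoxymethoxy)chroman-4-one
Conditions: 1-[3,5-bis(trifluoromethyl)phenyl]-3-[(9R)-6'-methoxycinchonan-9-yl]thiourea (quinidine-derived, 20 mol %), toluene, rt
Reagents that add atoms: none
Why: The quinuclidine nitrogen of the bifunctional catalyst takes up the proton of the only free phenol (the future O1) while the thiourea N–H bonds bind the C4 carbonyl oxygen, the phenoxide oxygen adds to the β-carbon (the future C2) of the enone, and protonation of the enolate at C3 completes the isomerisation. The closest known reaction type is the organocatalytic enantioselective intramolecular oxa-Michael addition of 2'-hydroxychalcones to flavanones, the laboratory counterpart of the chalcone isomerase reaction. Ring C closes in the 6-endo-trig mode. The new stereocentre C2 is controlled by the catalyst alone, whose chiral pocket should expose the Si face of the β-carbon and so give (2S). The step needs site selectivity between the two oxygens ortho to the acyl group, which is secured because the oxygen flanked by the geranyl chain is capped as a MOM ether, so only the 6-geranyl skeleton can form. It also needs slow uncatalysed and reverse reactions, which are secured by the absence of added achiral base, by the twisted 2',6'-dioxygenated aryl ketone that favours the closed form, and by the MOM cap on the ring B oxygen, which blocks quinone-methide-type ring opening.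

Step 9
Reactants: 16 (2S)-2-[3,5-dimethoxy-4-(methoxymethoxy)phenyl]-6-geranyl-5,7-bis(methoxymethoxy)chroman-4-one
Product: 17 (2S)-6-geranyl-5,7-dihydroxy-2-(4-hydroxy-3,5-dimethoxyphenyl)chroman-4-one (target)
Conditions: conc. aq HCl (cat.), MeOH, 40 °C, short reaction time
Reagents that add atoms: none
Why: Acid-catalysed transacetalisation to methanol removes the three phenolic MOM groups, C2 should hold because flavanone ring opening needs phenoxide or enolate formation that dilute acid suppresses, and the brief mild exposure should spare the geranyl alkenes.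

Compound list
1 | resorcinol (benzene-1,3-diol) | Oc1cccc(O)c1 | starting material
2 | 1,3-bis(methoxymethoxy)benzene | COCOc1cccc(OCOC)c1 | intermediate
3 | geranyl bromide, (2E)-1-bromo-3,7-dimethylocta-2,6-diene | BrC/C=C(\C)CCC=C(C)C | starting material
4 | [2,6-bis(methoxymethoxy)phenyl]lithium | [Li]c1c(OCOC)cccc1OCOC | intermediate
5 | 2-geranyl-1,3-bis(methoxymethoxy)benzene | COCOc1cccc(OCOC)c1C/C=C(\C)CCC=C(C)C | intermediate
6 | 2-[4-geranyl-3,5-bis(methoxymethoxy)phenyl]-4,4,5,5-tetramethyl-1,3,2-dioxaborolane | COCOc1cc(B2OC(C)(C)C(C)(C)O2)cc(OCOC)c1C/C=C(\C)CCC=C(C)C | intermediate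
7 | 4-geranyl-3,5-bis(methoxymethoxy)phenol | COCOc1cc(O)cc(OCOC)c1C/C=C(\C)CCC=C(C)C | intermediate
8 | 1-(1-ethoxyethoxy)-4-geranyl-3,5-bis(methoxymethoxy)benzene (racemic at the acetal carbon) | CCOC(C)Oc1cc(OCOC)c(C/C=C(\C)CCC=C(C)C)c(OCOC)c1 | intermediate
9 | syringaldehyde (4-hydroxy-3,5-dimethoxybenzaldehyde) | COc1cc(C=O)cc(OC)c1O | starting material
10 | 3,5-dimethoxy-4-(methoxymethoxy)benzaldehyde | COCOc1c(OC)cc(C=O)cc1OC | intermediate
11 | diethyl [2-(methoxy(methyl)amino)-2-oxoethyl]phosphonate | CCOP(=O)(CC(=O)N(C)OC)OCC | starting material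
12 | (E)-3-[3,5-dimethoxy-4-(methoxymethoxy)phenyl]-N-methoxy-N-methylprop-2-enamide | COCOc1c(OC)cc(/C=C/C(=O)N(C)OC)cc1OC | intermediate
13 | [6-(1-ethoxyethoxy)-3-geranyl-2,4-bis(methoxymethoxy)phenyl]lithium | [Li]c1c(OC(C)OCC)cc(OCOC)c(C/C=C(\C)CCC=C(C)C)c1OCOC | intermediate
14 | (E)-1-[6-(1-ethoxyethoxy)-3-geranyl-2,4-bis(methoxymethoxy)phenyl]-3-[3,5-dimethoxy-4-(methoxymethoxy)phenyl]prop-2-en-1-one | CCOC(C)Oc1cc(OCOC)c(C/C=C(\C)CCC=C(C)C)c(OCOC)c1C(=O)/C=C/c1cc(OC)c(OCOC)c(OC)c1 | intermediate
15 | (E)-1-[3-geranyl-6-hydroxy-2,4-bis(methoxymethoxy)phenyl]-3-[3,5-dimethoxy-4-(methoxymethoxy)phenyl]prop-2-en-1-one | Oc1cc(OCOC)c(C/C=C(\C)CCC=C(C)C)c(OCOC)c1C(=O)/C=C/c1cc(OC)c(OCOC)c(OC)c1 | intermediate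
16 | (2S)-2-[3,5-dimethoxy-4-(methoxymethoxy)phenyl]-6-geranyl-5,7-bis(methoxymethoxy)chroman-4-one | COc1cc([C@@H]2CC(=O)c3c(cc(OCOC)c(C/C=C(\C)CCC=C(C)C)c3OCOC)O2)cc(OC)c1OCOC | intermediate
17 | (2S)-6-geranyl-5,7-dihydroxy-2-(4-hydroxy-3,5-dimethoxyphenyl)chroman-4-one | COc1cc([C@@H]2CC(=O)c3c(cc(O)c(C/C=C(\C)CCC=C(C)C)c3O)O2)cc(OC)c1O | target

Total step count: 9. Longest linear sequence: 7 (steps 1, 2, 3, 4, 7, 8, 9).

Steps most likely to fail

**Step 8.**
- What may go wrong: turnover may be slow because the electron-rich ring B lowers the electrophilicity of the β-carbon. Facial discrimination may be insufficient, and enantiopurity may erode through reversible ring opening on long exposure to the basic catalyst.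
- Fallback idea: the stereocentre is set before ring closure, and the O1–C2 bond is then made by substitution. The fallback sets out from 14, isolated after the acetic acid quench of step 7, and returns at 16.
- Sequence:
  - Copper-catalysed asymmetric conjugate borylation (CuCl, NaOt-Bu, a Josiphos-type ligand of the enantiomeric series that delivers the R product, B2pin2, MeOH, THF) should give the (R)-β-boryl ketone F1.
  - Oxidation with NaBO3·4H2O in THF/water, with retention, gives the EE-protected (R)-β-hydroxy ketone F2.
  - PPTS in MeOH frees the phenol to give the (R)-hydroxy phenol F3.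
  - Mitsunobu cyclisation (PPh3, DIAD, toluene, 0 °C) with inversion at the benzylic carbon gives 16.

**Step 7.**
- What may go wrong: the doubly activated benzylic–allylic CH2 of the geranyl chain may be deprotonated in competition with the ring. The hindered, strongly basic aryllithium may also break down the Weinreb amide instead of adding to its carbonyl group.
- Fallback idea: the route avoids organolithium chemistry, sets out from 7 and returns at 15.
- Sequence:
  - Magnesium-phenoxide-directed ortho-formylation (MgCl2, Et3N, paraformaldehyde, MeCN, reflux; Casnati–Skattebøl reaction) gives the salicylaldehyde F4.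
  - Excess MeMgBr in THF gives the racemic carbinol F5.
  - MnO2 in CH2Cl2 gives the acetophenone F6.
  - Claisen–Schmidt condensation with 10 (KOH, EtOH, rt), in which the product stays open as its phenoxide, gives 15.

**Step 3.**
- What may go wrong: iridium boryl and hydride species may hydroborate or isomerise the geranyl alkenes during the C–H borylation.
- Fallback idea: the borylation is moved ahead of the geranylation so that the iridium catalyst never meets an alkene. The fallback sets out from 2 and returns at 7.
- Sequence: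
  - 2 is borylated at its only unhindered position under the same catalyst to the arylboronate F7.
  - Oxidation with H2O2/NaOH gives the phenol F8.
  - TIPSCl and imidazole in DMF give the silyl ether F9.
  - n-BuLi metalates between the two OMOM groups, because the bulky, non-coordinating silyloxy group shields its own ortho positions, and gives the aryllithium F10.
  - Alkylation with 3 gives the geranylated silyl ether F11, and TBAF in THF then gives 7.

Further compounds
F1 | step 8 | (3R)-1-[6-(1-ethoxyethoxy)-3-geranyl-2,4-bis(methoxymethoxy)phenyl]-3-[3,5-dimethoxy-4-(methoxymethoxy)phenyl]-3-(4,4,5,5-tetramethyl-1,3,2-dioxaborolan-2-yl)propan-1-one | CC1(C)OB(OC1(C)C)[C@H](CC(=O)c1c(OC(C)OCC)cc(OCOC)c(C/C=C(\C)CCC=C(C)C)c1OCOC)c1cc(OC)c(OCOC)c(OC)c1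
F2 | step 8 | (3R)-1-[6-(1-ethoxyethoxy)-3-geranyl-2,4-bis(methoxymethoxy)phenyl]-3-hydroxy-3-[3,5-dimethoxy-4-(methoxymethoxy)phenyl]propan-1-one | O[C@H](CC(=O)c1c(OC(C)OCC)cc(OCOC)c(C/C=C(\C)CCC=C(C)C)c1OCOC)c1cc(OC)c(OCOC)c(OC)c1
F3 | step 8 | (3R)-1-[3-geranyl-6-hydroxy-2,4-bis(methoxymethoxy)phenyl]-3-hydroxy-3-[3,5-dimethoxy-4-(methoxymethoxy)phenyl]propan-1-one | O[C@H](CC(=O)c1c(O)cc(OCOC)c(C/C=C(\C)CCC=C(C)C)c1OCOC)c1cc(OC)c(OCOC)c(OC)c1
F4 | step 7 | 3-geranyl-6-hydroxy-2,4-bis(methoxymethoxy)benzaldehyde | O=Cc1c(O)cc(OCOC)c(C/C=C(\C)CCC=C(C)C)c1OCOC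
F5 | step 7 | 1-[3-geranyl-6-hydroxy-2,4-bis(methoxymethoxy)phenyl]ethanol (racemic) | CC(O)c1c(O)cc(OCOC)c(C/C=C(\C)CCC=C(C)C)c1OCOC
F6 | step 7 | 1-[3-geranyl-6-hydroxy-2,4-bis(methoxymethoxy)phenyl]ethanone | CC(=O)c1c(O)cc(OCOC)c(C/C=C(\C)CCC=C(C)C)c1OCOC
F7 | step 3 | 2-[3,5-bis(methoxymethoxy)phenyl]-4,4,5,5-tetramethyl-1,3,2-dioxaborolane | COCOc1cc(B2OC(C)(C)C(C)(C)O2)cc(OCOC)c1
F8 | step 3 | 3,5-bis(methoxymethoxy)phenol | COCOc1cc(O)cc(OCOC)c1
F9 | step 3 | [3,5-bis(methoxymethoxy)phenoxy]triisopropylsilane | COCOc1cc(O[Si](C(C)C)(C(C)C)C(C)C)cc(OCOC)c1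
F10 | step 3 | [2,6-bis(methoxymethoxy)-4-(triisopropylsilyloxy)phenyl]lithium | [Li]c1c(OCOC)cc(O[Si](C(C)C)(C(C)C)C(C)C)cc1OCOC
F11 | step 3 | [4-geranyl-3,5-bis(methoxymethoxy)phenoxy]triisopropylsilane | COCOc1cc(O[Si](C(C)C)(C(C)C)C(C)C)cc(OCOC)c1C/C=C(\C)CCC=C(C)C
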